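**Strategy.** The route rests on ring B (drimane numbering: C5–C6–C7–C8–C9–C10). It is a cyclohexene whose two-carbon edge C9–C10 carries the CH2OAr arm and the angular methyl cis to each other, and whose four-carbon edge C5–C8 ends in the methyl-bearing C8. An intramolecular Diels–Alder reaction of an acyclic (2E,8E,10E)-trienal forms C8–C9 and C5–C10 at once: the (E)-β-methyl enal supplies C11/C9/C10, the (E,E)-diene C5–C8, and the four-carbon tether with the (S)-silyloxy carbon C3 and the gem-dimethyl C4 closes ring A. One operation builds the trans-decalin and sets C5, C9 and C10 from C3; the ring-B double bond is then shifted from C6=C7 to C7=C8.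

Key step: step 8

Remark on the chemistry: drimane numbering is used for the decalin carbons (C3 carbinol, C4 gem-dimethyl, C5 ring-fusion CH, C8 methyl-bearing carbon, C9 carries C11H2O, C10 angular methyl). TBS = tert-butyldimethylsilyl. (+)-Ipc2BH is the diisopinocampheylborane made from (−)-α-pinene and BH3·SMe2.

**Step 1**
Reactants: 1 pent-4-yn-1-ol
Product: 2 pent-4-ynal
Conditions: TEMPO (10 mol %), PhI(OAc)2, CH2Cl2, 23 °C; NaHCO3 wash, short-path distillation
Reagents that add atoms: none
Why: Oxoammonium (TEMPO) oxidation of a primary alcohol should stop at the aldehyde and leave the terminal alkyne untouched.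

**Step 2**
Reactants: 2 pent-4-ynal; 3 3-methylbuta-1,2-diene
Product: 5 (4S)-3,3-dimethyloct-1-en-7-yn-4-ol, via prenylborane 4 (not isolated)
Conditions: (+)-Ipc2BH, 3, THF, −25 °C; then 2, Et2O, −78 °C; then NaOH, H2O2, 0 → 23 °C
Reagents that add atoms: none
Why: Brown asymmetric tert-prenylation, in which hydroboration of the allene puts boron on the unsubstituted terminus and the prenylborane then adds through its dimethyl terminus in a chair-like six-membered transition state whose isopinocampheyl groups expose the Re face of the aldehyde, which should set the (S)-carbinol next to the new quaternary carbon.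

**Step 3**
Reactants: 5 (4S)-3,3-dimethyloct-1-en-7-yn-4-ol
Product: 6 tert-butyl{[(4S)-3,3-dimethyloct-1-en-7-yn-4-yl]oxy}dimethylsilane
Conditions: TBSOTf, 2,6-lutidine, CH2Cl2, 0 °C
Reagents that add atoms: tert-butyldimethylsilyl trifluoromethanesulfonate, CC(C)(C)[Si](C)(C)OS(=O)(=O)C(F)(F)F
Why: Silylation with the silyl triflate overcomes the hindrance of the neopentyl-type secondary alcohol, and the ether blocks retro-aldol cleavage of the β-oxygenated aldehyde made in the next step.

**Step 4**
Reactants: 6 tert-butyl{[(4S)-3,3-dimethyloct-1-en-7-yn-4-yl]oxy}dimethylsilane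
Product: 8 (3S)-3-[(tert-butyldimethylsilyl)oxy]-2,2-dimethylhept-6-ynal, via ozonide 7 (not isolated)
Conditions: O3, CH2Cl2, −78 °C (Sudan Red 7B end point); then PPh3, −78 → 23 °C
Reagents that add atoms: ozone, [O-][O+]=O
Why: Ozonolysis with reductive work-up, in which ozone adds to the terminal alkene much faster than to the alkyne, should cleave only the vinyl group and give an α-quaternary aldehyde that cannot epimerise.

**Step 5**
Reactants: 8 (3S)-3-[(tert-butyldimethylsilyl)oxy]-2,2-dimethylhept-6-ynal; 9 [(2E)-but-2-en-1-yl](triphenyl)phosphonium bromide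
Product: 12 tert-butyl{[(5S,7E,9E)-6,6-dimethylundeca-7,9-dien-1-yn-5-yl]oxy}dimethylsilane, via crotyl ylide 10 (not isolated), via 7Z-dienyne 11 (not isolated)
Conditions: 9, n-BuLi, THF, −78 → 0 °C; then 8, −78 → 23 °C; then I2 (5 mol %), CH2Cl2, daylight, 23 °C
Reagents that add atoms: none
Why: Wittig olefination with the semi-stabilised crotyl ylide builds the diene, and iodine-catalysed equilibration should convert the 7Z isomer into the 7E isomer, which is strongly favoured next to the quaternary carbon, while a minor 9Z component is expected to stay unreactive in the later cycloaddition.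

**Step 6**
Reactants: 12 tert-butyl{[(5S,7E,9E)-6,6-dimethylundeca-7,9-dien-1-yn-5-yl]oxy}dimethylsilane
Product: 15 (2E,6S,8E,10E)-6-[(tert-butyldimethylsilyl)oxy]-3,7,7-trimethyldodeca-2,8,10-trien-1-ol, via alkenylalane 13 (not isolated), via lithium alanate 14 (not isolated)
Conditions: Me3Al, Cp2ZrCl2 (25 mol %), CH2Cl2, 0 → 23 °C; then n-BuLi, THF, −78 °C; then (CH2O)n, −78 → 23 °C
Reagents that add atoms: trimethylaluminium, C[Al](C)C; paraformaldehyde (as formaldehyde), C=O
Why: Negishi zirconium-catalysed carboalumination adds methyl and aluminium syn across the terminal alkyne (methyl to the internal carbon), and the alanate is hydroxymethylated with retention, which should give the (E)-trisubstituted allylic alcohol while the internal conjugated diene stays untouched.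

**Step 7**
Reactants: 15 (2E,6S,8E,10E)-6-[(tert-butyldimethylsilyl)oxy]-3,7,7-trimethyldodeca-2,8,10-trien-1-ol
Product: 16 (2E,6S,8E,10E)-6-[(tert-butyldimethylsilyl)oxy]-3,7,7-trimethyldodeca-2,8,10-trienal
Conditions: MnO2, CH2Cl2, 23 °C
Reagents that add atoms: none
Why: MnO2 oxidises only the allylic alcohol and should stop at the enal without changing the E geometry or the diene.

**Step 8**
Reactants: 16 (2E,6S,8E,10E)-6-[(tert-butyldimethylsilyl)oxy]-3,7,7-trimethyldodeca-2,8,10-trienal
Product: 18 [(1S,2S,4aR,6S,8aS)-6-[(tert-butyldimethylsilyl)oxy]-2,5,5,8a-tetramethyl-1,2,4a,5,6,7,8,8a-octahydronaphthalen-1-yl]methanol, via cycloadduct aldehyde 17 (not isolated)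
Conditions: Me2AlCl (1.2 equiv), CH2Cl2, −78 → −20 °C; then NaBH4, EtOH, −20 → 0 °C
Reagents that add atoms: none
Why: Me2AlCl binds the formyl oxygen and lowers the LUMO of the (E)-enal, which adds across the (E,E)-diene in a concerted but asynchronous normal-demand intramolecular Diels–Alder reaction (the C5–C10 bond leading), and NaBH4 then reduces the aluminium-bound aldehyde 17 in the same flask before C9 can epimerise. The closest known reaction type is the Lewis-acid-promoted cyclisation of terminally activated (2E,8E,10E)-trienals and trienoates to trans-fused octalins. Ring B closes as the six-membered ring of the [4+2] cycloadduct, and ring A closes in the fused mode through the four-atom tether held in a chair-like arrangement. C9 and C10 follow from suprafacial addition to the (E)-alkene (CH2O arm and angular methyl cis); C5 and C8 follow from the endo position of the formyl group under the diene with the tether anti (trans ring fusion, 8β-methyl); the absolute sense follows from the (S)-silyloxy carbon, which should sit equatorial on the forming chair. The step needs endo over exo selectivity and one of the two diene faces: the first is supported by the terminal position of the activating group under Lewis acid conditions, the second by the resident stereocentre next to the gem-dimethyl carbon.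

**Step 9**
Reactants: 18 [(1S,2S,4aR,6S,8aS)-6-[(tert-butyldimethylsilyl)oxy]-2,5,5,8a-tetramethyl-1,2,4a,5,6,7,8,8a-octahydronaphthalen-1-yl]methanol; 19 isofraxidin (7-hydroxy-6,8-dimethoxy-2H-chromen-2-one)
Product: 20 7-{[(1S,2S,4aR,6S,8aS)-6-[(tert-butyldimethylsilyl)oxy]-2,5,5,8a-tetramethyl-1,2,4a,5,6,7,8,8a-octahydronaphthalen-1-yl]methoxy}-6,8-dimethoxy-2H-chromen-2-one
Conditions: PPh3, DIAD, THF, 0 → 45 °C
Reagents that add atoms: none
Why: Mitsunobu etherification, in which the acidic 7-hydroxycoumarin protonates the betaine and displaces the alkoxyphosphonium ion at the primary carbon by SN2, so no stereocentre is touched.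

**Step 10**
Reactants: 20 (the C6=C7 aryl ether from step 9)
Product: 21 7-{[(1S,4aR,6S,8aS)-6-[(tert-butyldimethylsilyl)oxy]-2,5,5,8a-tetramethyl-1,4,4a,5,6,7,8,8a-octahydronaphthalen-1-yl]methoxy}-6,8-dimethoxy-2H-chromen-2-one
Conditions: RuHCl(CO)(PPh3)3 (10 mol %), toluene, 100 °C
Reagents that add atoms: none
Why: Ruthenium hydride catalysed alkene isomerisation by insertion and β-hydride elimination, in which hydride adds to C6 from the open α face and ruthenium at C7 removes the α hydrogen of C8, should release the trisubstituted C7=C8 alkene and relieve the 1,3-diaxial contact of the 8β and 10β methyl groups, while further migration would need a tertiary alkylruthenium at C8 and is expected to be slow.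

**Step 11**
Reactants: 21 (the C7=C8 silyl ether from step 10)
Product: 22 7-{[(1S,4aR,6S,8aS)-6-hydroxy-2,5,5,8a-tetramethyl-1,4,4a,5,6,7,8,8a-octahydronaphthalen-1-yl]methoxy}-6,8-dimethoxy-2H-chromen-2-one (target)
Conditions: HF·pyridine, pyridine, THF, 0 → 40 °C
Reagents that add atoms: none
Why: Fluoride cleavage of the hindered secondary silyl ether under buffered conditions should spare the coumarin lactone, the aryl ether and the trisubstituted alkene and release the (3S)-alcohol.

**Compound list**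

1 | pent-4-yn-1-ol | C#CCCCO | starting material
2 | pent-4-ynal | C#CCCC=O | intermediate
3 | 3-methylbuta-1,2-diene | CC(C)=C=C | starting material
4 | (3-methylbut-2-en-1-yl)diisopinocampheylborane (from (+)-Ipc2BH) | CC(C)=CCB([C@H]1C[C@H]2C[C@@H]([C@@H]1C)C2(C)C)[C@H]1C[C@H]2C[C@@H]([C@@H]1C)C2(C)C | intermediate
5 | (4S)-3,3-dimethyloct-1-en-7-yn-4-ol | C#CCC[C@H](O)C(C)(C)C=C | intermediate
6 | tert-butyl{[(4S)-3,3-dimethyloct-1-en-7-yn-4-yl]oxy}dimethylsilane | C#CCC[C@H](O[Si](C)(C)C(C)(C)C)C(C)(C)C=C | intermediate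
7 | tert-butyldimethyl{[(3S)-2-methyl-2-(1,2,4-trioxolan-3-yl)hept-6-yn-3-yl]oxy}silane (ozonide) | C#CCC[C@H](O[Si](C)(C)C(C)(C)C)C(C)(C)C1OCOO1 | intermediate
8 | (3S)-3-[(tert-butyldimethylsilyl)oxy]-2,2-dimethylhept-6-ynal | C#CCC[C@H](O[Si](C)(C)C(C)(C)C)C(C)(C)C=O | intermediate
9 | [(2E)-but-2-en-1-yl](triphenyl)phosphonium bromide | C/C=C/C[P+](c1ccccc1)(c1ccccc1)c1ccccc1.[Br-] | starting material
10 | [(2E)-but-2-en-1-ylidene](triphenyl)-λ5-phosphane | C/C=C/C=P(c1ccccc1)(c1ccccc1)c1ccccc1 | intermediate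
11 | tert-butyl{[(5S,7Z,9E)-6,6-dimethylundeca-7,9-dien-1-yn-5-yl]oxy}dimethylsilane | C#CCC[C@H](O[Si](C)(C)C(C)(C)C)C(C)(C)/C=C\C=C\C | intermediate
12 | tert-butyl{[(5S,7E,9E)-6,6-dimethylundeca-7,9-dien-1-yn-5-yl]oxy}dimethylsilane | C#CCC[C@H](O[Si](C)(C)C(C)(C)C)C(C)(C)/C=C/C=C/C | intermediate
13 | dimethyl[(1E,5S,7E,9E)-5-[(tert-butyldimethylsilyl)oxy]-2,6,6-trimethylundeca-1,7,9-trien-1-yl]alumane | C[Al](C)/C=C(\C)CC[C@H](O[Si](C)(C)C(C)(C)C)C(C)(C)/C=C/C=C/C | intermediate
14 | lithium butyl(dimethyl)[(1E,5S,7E,9E)-5-[(tert-butyldimethylsilyl)oxy]-2,6,6-trimethylundeca-1,7,9-trien-1-yl]alanuide | [Li+].CCCC[Al-](C)(C)/C=C(\C)CC[C@H](O[Si](C)(C)C(C)(C)C)C(C)(C)/C=C/C=C/C | intermediate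
15 | (2E,6S,8E,10E)-6-[(tert-butyldimethylsilyl)oxy]-3,7,7-trimethyldodeca-2,8,10-trien-1-ol | OC/C=C(\C)CC[C@H](O[Si](C)(C)C(C)(C)C)C(C)(C)/C=C/C=C/C | intermediate
16 | (2E,6S,8E,10E)-6-[(tert-butyldimethylsilyl)oxy]-3,7,7-trimethyldodeca-2,8,10-trienal | O=C/C=C(\C)CC[C@H](O[Si](C)(C)C(C)(C)C)C(C)(C)/C=C/C=C/C | intermediate
17 | (1S,2S,4aR,6S,8aS)-6-[(tert-butyldimethylsilyl)oxy]-2,5,5,8a-tetramethyl-1,2,4a,5,6,7,8,8a-octahydronaphthalene-1-carbaldehyde | O=C[C@H]1[C@@H](C)C=C[C@H]2C(C)(C)[C@@H](O[Si](C)(C)C(C)(C)C)CC[C@]12C | intermediate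
18 | [(1S,2S,4aR,6S,8aS)-6-[(tert-butyldimethylsilyl)oxy]-2,5,5,8a-tetramethyl-1,2,4a,5,6,7,8,8a-octahydronaphthalen-1-yl]methanol | OC[C@H]1[C@@H](C)C=C[C@H]2C(C)(C)[C@@H](O[Si](C)(C)C(C)(C)C)CC[C@]12C | intermediate
19 | isofraxidin (7-hydroxy-6,8-dimethoxy-2H-chromen-2-one) | COc1cc2ccc(=O)oc2c(OC)c1O | starting material
20 | 7-{[(1S,2S,4aR,6S,8aS)-6-[(tert-butyldimethylsilyl)oxy]-2,5,5,8a-tetramethyl-1,2,4a,5,6,7,8,8a-octahydronaphthalen-1-yl]methoxy}-6,8-dimethoxy-2H-chromen-2-one | COc1cc2ccc(=O)oc2c(OC)c1OC[C@H]1[C@@H](C)C=C[C@H]2C(C)(C)[C@@H](O[Si](C)(C)C(C)(C)C)CC[C@]12C | intermediate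
21 | 7-{[(1S,4aR,6S,8aS)-6-[(tert-butyldimethylsilyl)oxy]-2,5,5,8a-tetramethyl-1,4,4a,5,6,7,8,8a-octahydronaphthalen-1-yl]methoxy}-6,8-dimethoxy-2H-chromen-2-one | COc1cc2ccc(=O)oc2c(OC)c1OC[C@H]1C(C)=CC[C@H]2C(C)(C)[C@@H](O[Si](C)(C)C(C)(C)C)CC[C@]12C | intermediate
22 | 7-{[(1S,4aR,6S,8aS)-6-hydroxy-2,5,5,8a-tetramethyl-1,4,4a,5,6,7,8,8a-octahydronaphthalen-1-yl]methoxy}-6,8-dimethoxy-2H-chromen-2-one | COc1cc2ccc(=O)oc2c(OC)c1OC[C@H]1C(C)=CC[C@H]2C(C)(C)[C@@H](O)CC[C@]12C | target

**Totals**

Total step count: 11.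
Longest linear sequence: 11 steps (1 → 22); compounds 3, 9 and 19 enter as purchased materials.

**Three steps most likely to fail**

1. Step 8 (cycloaddition). The remote silyloxy stereocentre may discriminate the two diene faces poorly (the silyloxy group taking the axial position on the forming chair). The exo, cis-fused mode may also compete, because the angular methyl and the axial C4 methyl approach each other in the anti transition state. Fallback (auxiliary control in place of substrate control): setting out from trienal 16, Pinnick oxidation (NaClO2, NaH2PO4, 2-methylbut-2-ene) should give the trienoic acid F1. Activation as the pivaloyl mixed anhydride and acylation of lithiated (4S)-4-benzyl-1,3-oxazolidin-2-one should give the trienimide F2. Me2AlCl-promoted cycloaddition of the chelated s-cis imide, whose benzyl group blocks the diene face that leads to the wrong ring-B configuration and whose chelate raises the endo preference, should give the cycloadduct imide F3. LiBH4 cleavage releases the auxiliary and comes back to alcohol 18.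

2. Step 10 (double-bond shift). The migration may stall, may run on to the tetrasubstituted C8=C9 position or may go towards C5. Fallback (functional-group route to the C7=C8 alkene in place of catalytic migration): setting out from alcohol 18, hydroboration with BH3·THF and oxidative work-up (NaOH, H2O2) should place the hydroxyl at the less hindered C7 from the α face and give the 7α,11-diol F4. Mitsunobu coupling with 19 at the primary hydroxyl should give the aryl ether alcohol F5, and Dess–Martin oxidation the C7 ketone F6. Enolisation under thermodynamic control towards the more substituted C8 with trapping (Tf2O, 2,6-di-tert-butyl-4-methylpyridine) should give the C7=C8 enol triflate F7. Reduction with Pd(OAc)2, PPh3, Bu3N and HCO2H replaces the triflate by hydrogen and comes back to 21.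

3. Step 9 (ether formation). Displacement at the hindered primary carbon by the doubly ortho-substituted phenol may be slow, and elimination of the activated alcohol may compete. Fallback (sulfonate displacement in place of redox condensation): setting out from alcohol 18, Tf2O and 2,6-lutidine at −78 °C should give the primary triflate F8, which the caesium phenoxide of 19 (Cs2CO3, DMF, 0 → 23 °C) should displace to come back to 20.

**Further compounds**

F1 | step 8 | (2E,6S,8E,10E)-6-[(tert-butyldimethylsilyl)oxy]-3,7,7-trimethyldodeca-2,8,10-trienoic acid | OC(=O)/C=C(\C)CC[C@H](O[Si](C)(C)C(C)(C)C)C(C)(C)/C=C/C=C/C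
F2 | step 8 | (4S)-4-benzyl-3-[(2E,6S,8E,10E)-6-[(tert-butyldimethylsilyl)oxy]-3,7,7-trimethyldodeca-2,8,10-trienoyl]-1,3-oxazolidin-2-one | O=C(/C=C(\C)CC[C@H](O[Si](C)(C)C(C)(C)C)C(C)(C)/C=C/C=C/C)N1[C@@H](Cc2ccccc2)COC1=O
F3 | step 8 | (4S)-4-benzyl-3-{[(1S,2S,4aR,6S,8aS)-6-[(tert-butyldimethylsilyl)oxy]-2,5,5,8a-tetramethyl-1,2,4a,5,6,7,8,8a-octahydronaphthalen-1-yl]carbonyl}-1,3-oxazolidin-2-one | O=C([C@H]1[C@@H](C)C=C[C@H]2C(C)(C)[C@@H](O[Si](C)(C)C(C)(C)C)CC[C@]12C)N1[C@@H](Cc2ccccc2)COC1=O
F4 | step 10 | 3β-[(tert-butyldimethylsilyl)oxy]-8αH-drimane-7α,11-diol | OC[C@H]1[C@@H](C)[C@H](O)C[C@H]2C(C)(C)[C@@H](O[Si](C)(C)C(C)(C)C)CC[C@]12C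
F5 | step 10 | 7-({3β-[(tert-butyldimethylsilyl)oxy]-7α-hydroxy-8αH-driman-11-yl}oxy)-6,8-dimethoxy-2H-chromen-2-one | COc1cc2ccc(=O)oc2c(OC)c1OC[C@H]1[C@@H](C)[C@H](O)C[C@H]2C(C)(C)[C@@H](O[Si](C)(C)C(C)(C)C)CC[C@]12C
F6 | step 10 | 7-({3β-[(tert-butyldimethylsilyl)oxy]-7-oxo-8αH-driman-11-yl}oxy)-6,8-dimethoxy-2H-chromen-2-one | COc1cc2ccc(=O)oc2c(OC)c1OC[C@H]1[C@@H](C)C(=O)C[C@H]2C(C)(C)[C@@H](O[Si](C)(C)C(C)(C)C)CC[C@]12C
F7 | step 10 | 3β-[(tert-butyldimethylsilyl)oxy]-11-[(6,8-dimethoxy-2-oxo-2H-chromen-7-yl)oxy]drim-7-en-7-yl trifluoromethanesulfonate | COc1cc2ccc(=O)oc2c(OC)c1OC[C@H]1C(C)=C(OS(=O)(=O)C(F)(F)F)C[C@H]2C(C)(C)[C@@H](O[Si](C)(C)C(C)(C)C)CC[C@]12C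
F8 | step 9 | 3β-[(tert-butyldimethylsilyl)oxy]-8αH-drim-6-en-11-yl trifluoromethanesulfonate | O=S(=O)(OC[C@H]1[C@@H](C)C=C[C@H]2C(C)(C)[C@@H](O[Si](C)(C)C(C)(C)C)CC[C@]12C)C(F)(F)F
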